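Whatever goes in, substrate (A), intermediate (I), target (P) and uncatalysed product (V) add up to the substrate charged so far, so we can get the unread I by subtraction.

| flask | substrate | reagent | free catalyst | second catalyst | remark | time |
|---|---|---|---|---|---|---|
| larch | 0.050 M | 0.065 M | 5.5 mM | 0.10 mM | run made earlier |  |
| elm | 0.025 M | 0.065 M | 5.5 mM | 0.10 mM | run made earlier |  |
| maple | 0.038 M | 0.065 M | 5.5 mM | 0.10 mM | run made earlier |  |
| oak | 0.050 M | 0.065 M | 5.5 mM | 0.050 mM | run made earlier |  |
| green | 0.050 M (fed, over 15 h) | 0.0650 M | 5.5 mM | 0.10 mM | all else is in the flask from the start; the feed brings no volume worth counting | 20 h |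
| red | 0.050 M | 0.0650 M | 5.5 mM | 0.10 mM | everything together at the start | 20 h |
| blue | 0.050 M | 0.0650 M (fed, over 15 h) | 5.5 mM | 0.10 mM | all else is in the flask from the start; the feed brings no volume worth counting | 20 h |
| teal | 0.050 M (in portions, 2, over 15 h) | 0.0650 M | 5.5 mM | 0.10 mM | first portion at the start, last at 15 h | 20 h |

| run | time / h | target / % | uncatalysed product / % |
|---|---|---|---|
| larch | 2.50 | 0 | 1.7 |
| larch | 8.00 | 5.5 | 4.9 |
| larch | 12.0 | 9.3 | 5.4 |
| larch | 20.0 | 20.1 | 7.7 |
| elm | 4.00 | 1.5 | 2.1 |
| elm | 8.00 | 4.6 | 4.3 |
| elm | 12.0 | 9.4 | 6.1 |
| elm | 15.0 | 13.7 | 7.5 |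
| maple | 2.00 | 0.4 | 2.1 |
| maple | 6.00 | 3.4 | 4.5 |
| maple | 10.0 | 7.4 | 5.4 |
| maple | 15.0 | 13.4 | 7.4 |
| oak | 4.00 | 1.2 | 2.3 |
| oak | 8.00 | 2.5 | 3.3 |
| oak | 12.0 | 4.8 | 6.4 |
| oak | 15.0 | 7.4 | 6.7 |

(scatter of a reading: 0.5 percentage points)

- what may be going on: substrate + reagent -> uncatalysed product; substrate + free catalyst -> free catalyst + intermediate; reagent + second catalyst + intermediate -> second catalyst + target

- the flask that comes out highest in share of target in target plus uncatalysed product, or "all alike" when all lie within 1.5 percentage points (green / red / blue / teal / all alike)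
- share of target in target plus uncatalysed product at the end, green
- share of target in target plus uncatalysed product at the end, red
- share of target in target plus uncatalysed product at the end, blue
- share of target in target plus uncatalysed product at the end, teal

We build a ladder of times from larch, which has the same charges as red, and every value read from it carries the scatter of the readings.

1. V rises at 0.00680 h⁻¹ of the charge early and 0.00287 h⁻¹ late. Taking reagent as roughly constant, about 42.3% of A stands near 16.0 h, and subtraction gives I about 36.5%.

2. On these readings, A halves in about 12.9 h, I goes to P with a half-life near 18.7 h, and A goes to V alone with a half-life near 102 h. The side step is thus slower than the other two, and on this reckoning larch still holds A and I at 20 h.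

3. Both product-forming steps use reagent, so reagent cancels from the ratio of their rates, and a molecule's fork reads dP/dV = g·I/A. Here g, the exchange rate (a selectivity factor), is the ratio of the two step constants with second catalyst included, and the late slopes of larch put it near 5.44.

4. I/A starts at nothing, so V formed early is poorly exchanged. Larch reads a share of 72.3%, and feeding reagent late should beat that, while feeding substrate holds I/A down. Our order is blue, red, teal, green, so the thing to watch is the slope of P against V.

The forecast named blue, with green 65.5%, red 72.5%, blue 82% and teal 68%, on the grounds that “low early reagent starves the side reaction while intermediate banks up”.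

The flasks give blue on top, with green 63.0%, red 70.3%, blue 79.3% and teal 66.3%.

    substrate + reagent → uncatalysed product (k = 3.10 × 10⁻⁵ M⁻¹ s⁻¹)
    substrate + free catalyst → free catalyst + intermediate (k = 0.00230 M⁻¹ s⁻¹)
    reagent + second catalyst + intermediate → second catalyst + target (k = 1.90 M⁻² s⁻¹)

At 20.0 h blue holds I 41.0% and A 37.0%, so our larch reading of g, with its scatter, makes g·I/A about 6.02, an estimated momentary share of 85.8% against the 79.3% gathered over the run. The neighbouring flask is blue with free catalyst at 0.0022 M, less than 5.5 mM, and at 20.0 h it holds I 21.1% and A 63.8%. The same larch reading of g puts its g·I/A at about 1.80, an estimated momentary share of 64.3%, and its gathered share is 57.1%.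

The numbers in the tables were computed from invented constants; the scatter is artificial.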